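**Retrosynthetic overview**
- Asperchondol A comes from one global hydrogenation of a protected precursor: benzyl ether on the ring B phenol, diphenylmethylene ketal on the ring A catechol, internal alkyne in the side chain.
- The diarylmethane bond comes from a Suzuki–Miyaura coupling of a ring B aryl bromide with a ring A benzylic pinacol boronate (ortho-lithiation of ketal-protected 4-methylcatechol, then one-carbon boron homologation).
- The tertiary carbinol and the whole C6 side chain come from a metal-free, chiral-biphenol-catalysed enantioselective propargylation of 2-benzyloxy-4-bromoacetophenone with a new achiral α-isopropyl allenyl boronate, made in one step from 4-methylpent-2-yn-1-ol.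
- No carbocycle is built: both benzene rings are bought. The only ring formed is the temporary 1,3-dioxole on ring A (first step), opened again in the last step.

Assumption: (S)-3,3′-dibromo-BINOL is taken to give Si-face addition to the aryl methyl ketone (the (S)-carbinol), a sense recalled from the parent allyl- and propargylborations and not verified for this reagent; if the first run shows the opposite sense, the mirror-image catalyst is used and nothing else changes.

**Step 1**
Reactants: 1 4-methylbenzene-1,2-diol (4-methylcatechol)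
Product: 2 5-methyl-2,2-diphenyl-1,3-benzodioxole
Conditions: Ph2CCl2 (1.2 equiv), neat, 170 °C, 30 min
Reagents that add atoms: dichlorodiphenylmethane, ClC(Cl)(c1ccccc1)c1ccccc1
Why: Ketalisation of a catechol with a gem-dichloride (double substitution driven by loss of HCl) gives the diphenylmethylene ketal, which tolerates organolithium and palladium chemistry and is later removed by hydrogenolysis.

**Step 2**
Reactants: 2 5-methyl-2,2-diphenyl-1,3-benzodioxole
Product: 5 benzylic boronate 4,4,5,5-tetramethyl-2-[(6-methyl-2,2-diphenyl-1,3-benzodioxol-4-yl)methyl]-1,3,2-dioxaborolane, via aryllithium 3 (not isolated), via boronate complex 4 (not isolated)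
Conditions: n-BuLi (1.15 equiv), TMEDA, THF, −20 → 0 °C; then BrCH2Bpin (1.3 equiv), −78 °C → rt
Reagents that add atoms: 2-(bromomethyl)-4,4,5,5-tetramethyl-1,3,2-dioxaborolane, BrCB1OC(C)(C)C(C)(C)O1
Why: Directed ortho-metalation takes the oxygen-flanked C–H that is not crowded by the methyl group (C7 of 2), and the aryllithium adds to boron to give an ate complex whose 1,2-aryl shift expels bromide (Matteson homologation), placing the CH2–B unit at the ring A carbon that carries the benzylic link in the target.

**Step 3**
Reactants: 6 1-(4-bromo-2-hydroxyphenyl)ethanone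
Product: 7 1-[2-(benzyloxy)-4-bromophenyl]ethanone
Conditions: BnBr (1.1 equiv), K2CO3 (1.5 equiv), DMF, 60 °C
Reagents that add atoms: benzyl bromide, BrCc1ccccc1
Why: Williamson etherification of the phenoxide masks the chelating ortho-hydroxyl, which would otherwise bind boron and open an uncatalysed racemic pathway in step 5, with a group that the final hydrogenation removes.

**Step 4**
Reactants: 8 4-methylpent-2-yn-1-ol
Product: 9 allenyl boronate 4,4,5,5-tetramethyl-2-(4-methylpenta-1,2-dien-3-yl)-1,3,2-dioxaborolane
Conditions: B2pin2 (1.3 equiv), Cu(OAc)2 (5 mol %), Xantphos (6 mol %), Ti(O-i-Pr)4 (1.1 equiv), toluene, 60 °C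
Reagents that add atoms: bis(pinacolato)diboron, CC1(C)OB(OC1(C)C)B1OC(C)(C)C(C)(C)O1
Why: Copper-catalysed borylation of a propargylic alcohol: a boryl complex of monovalent copper adds across the alkyne with boron at the isopropyl-bearing carbon and the titanium-activated oxygen leaves by β-elimination (overall SN2′), a known alcohol-to-allenyl-boronate reaction type applied here to a primary substrate.

**Step 5**
Reactants: 7 1-[2-(benzyloxy)-4-bromophenyl]ethanone; 9 allenyl boronate 4,4,5,5-tetramethyl-2-(4-methylpenta-1,2-dien-3-yl)-1,3,2-dioxaborolane (1.8 equiv)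
Product: 11 (2S)-2-[2-(benzyloxy)-4-bromophenyl]-6-methylhept-4-yn-2-ol, via borate ester 10 (not isolated)
Conditions: (S)-3,3′-Br2-BINOL (15 mol %), PhCF3 (2 M), 50 °C, 48 h; then H2O
Reagents that add atoms: none
Why: Proposed new method: an achiral, α-branched, γ-unsubstituted allenyl boronate is used as a side-chain-complete propargyl donor in chiral-biphenol catalysis; the biphenol opens one B–O bond of the pinacol ester to give a more Lewis-acidic, internally hydrogen-bonded mixed boronate, the ketone binds to boron, and the C–C bond forms through a closed six-membered SE2′ transition state at the unsubstituted CH2 terminus, so the boron-bearing carbon (isopropyl pointing away from the ketone) becomes an alkyne carbon and only the internal alkyne can form, while the bromine-flanked pocket of the catalyst tells aryl from methyl and directs attack to the Si face to set the (S)-carbinol; the closest known reaction type is the chiral-biphenol-catalysed propargylation of ketones with unsubstituted or γ-substituted allenyl boronates, which has not been run with an α-alkyl, γ-unsubstituted reagent to deliver an internal alkyne.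

**Step 6**
Reactants: 11 (2S)-2-[2-(benzyloxy)-4-bromophenyl]-6-methylhept-4-yn-2-ol; 5 benzylic boronate 4,4,5,5-tetramethyl-2-[(6-methyl-2,2-diphenyl-1,3-benzodioxol-4-yl)methyl]-1,3,2-dioxaborolane (1.3 equiv)
Product: 12 (2S)-2-{2-(benzyloxy)-4-[(6-methyl-2,2-diphenyl-1,3-benzodioxol-4-yl)methyl]phenyl}-6-methylhept-4-yn-2-ol
Conditions: Pd(dppf)Cl2 (5 mol %), K3PO4 (3 equiv), 1,4-dioxane/H2O (5:1), 85 °C
Reagents that add atoms: none
Why: sp3–sp2 Suzuki–Miyaura coupling: the unhindered aryl bromide adds oxidatively to zerovalent palladium and the benzylic boronate (no β-hydrogens) transmetalates under aqueous phosphate, while the alkyne, tertiary alcohol, ketal and benzyl ether are inert and the stereocentre is not involved.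

**Step 7**
Reactants: 12 (2S)-2-{2-(benzyloxy)-4-[(6-methyl-2,2-diphenyl-1,3-benzodioxol-4-yl)methyl]phenyl}-6-methylhept-4-yn-2-ol
Product: 13 Asperchondol A, 3-{[3-hydroxy-4-[(2S)-2-hydroxy-6-methylheptan-2-yl]phenyl]methyl}-5-methylbenzene-1,2-diol
Conditions: H2 (1 atm), 10% Pd/C, EtOAc/MeOH (1:1), rt; work-up under argon
Reagents that add atoms: none
Why: Heterogeneous hydrogenation saturates the alkyne and hydrogenolyses both the benzyl ether and the benzylic C–O bonds of the diphenylmethylene ketal in one operation under neutral conditions that leave the tertiary benzylic alcohol and its configuration untouched.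

**Compound list**
1 | 4-methylbenzene-1,2-diol | Cc1ccc(O)c(O)c1 | starting material
2 | 5-methyl-2,2-diphenyl-1,3-benzodioxole | Cc1ccc2OC(c3ccccc3)(c3ccccc3)Oc2c1 | intermediate
3 | (6-methyl-2,2-diphenyl-1,3-benzodioxol-4-yl)lithium | Cc1cc([Li])c2OC(c3ccccc3)(c3ccccc3)Oc2c1 | intermediate
4 | lithium (bromomethyl)(6-methyl-2,2-diphenyl-1,3-benzodioxol-4-yl)(pinacolato)borate | [Li+].Cc1cc([B-]2(CBr)OC(C)(C)C(C)(C)O2)c2OC(c3ccccc3)(c3ccccc3)Oc2c1 | intermediate
5 | 4,4,5,5-tetramethyl-2-[(6-methyl-2,2-diphenyl-1,3-benzodioxol-4-yl)methyl]-1,3,2-dioxaborolane | Cc1cc(CB2OC(C)(C)C(C)(C)O2)c2OC(c3ccccc3)(c3ccccc3)Oc2c1 | intermediate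
6 | 1-(4-bromo-2-hydroxyphenyl)ethanone | CC(=O)c1ccc(Br)cc1O | starting material
7 | 1-[2-(benzyloxy)-4-bromophenyl]ethanone | CC(=O)c1ccc(Br)cc1OCc1ccccc1 | intermediate
8 | 4-methylpent-2-yn-1-ol | CC(C)C#CCO | starting material
9 | 4,4,5,5-tetramethyl-2-(4-methylpenta-1,2-dien-3-yl)-1,3,2-dioxaborolane | C=C=C(C(C)C)B1OC(C)(C)C(C)(C)O1 | intermediate
10 | 2-{[(2S)-2-[2-(benzyloxy)-4-bromophenyl]-6-methylhept-4-yn-2-yl]oxy}-4,4,5,5-tetramethyl-1,3,2-dioxaborolane | Brc1ccc([C@@](C)(OB2OC(C)(C)C(C)(C)O2)CC#CC(C)C)c(OCc2ccccc2)c1 | intermediate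
11 | (2S)-2-[2-(benzyloxy)-4-bromophenyl]-6-methylhept-4-yn-2-ol | Brc1ccc([C@@](C)(O)CC#CC(C)C)c(OCc2ccccc2)c1 | intermediate
12 | (2S)-2-{2-(benzyloxy)-4-[(6-methyl-2,2-diphenyl-1,3-benzodioxol-4-yl)methyl]phenyl}-6-methylhept-4-yn-2-ol | Cc1cc(Cc2ccc([C@@](C)(O)CC#CC(C)C)c(OCc3ccccc3)c2)c2OC(c3ccccc3)(c3ccccc3)Oc2c1 | intermediate
13 | Asperchondol A | Cc1cc(O)c(O)c(Cc2ccc([C@@](C)(O)CCCC(C)C)c(O)c2)c1 | target

**Step count**
Total: 7 steps. Longest linear sequence: 4 steps (steps 3, 5, 6, 7 from 6; equally steps 1, 2, 6, 7 from 1).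

**Three steps most likely to fail**

Step 5 (new reaction). The α-isopropyl group may slow ligand exchange at boron, and the ortho-benzyloxy ketone is less electrophilic and more twisted than acetophenone, so rate and enantioselectivity are both unproven. A moderate ee could be raised by crystallising 12. The fallback sets out from 7 and comes back to the route at 13; it uses only known chemistry and makes 9 unnecessary. Ketone 7 is allylated with allyldiisopropoxyborane under the established chiral-biphenol catalysis for aryl methyl ketones ((S)-3,3′-Br2-BINOL 15 mol %, PhCF3/toluene, −35 °C), which first gives diisopropyl (2S)-2-[2-(benzyloxy)-4-bromophenyl]pent-4-en-2-yl borate F1 and, after aqueous work-up, (2S)-2-[2-(benzyloxy)-4-bromophenyl]pent-4-en-2-ol F2. Cross-metathesis of F2 with excess 3-methylbut-1-ene (second-generation Hoveyda–Grubbs catalyst, (H2IMes)Cl2Ru(=CH-C6H4-2-O-i-Pr), CH2Cl2, 40 °C, sealed tube) gives (2S,4E)-2-[2-(benzyloxy)-4-bromophenyl]-6-methylhept-4-en-2-ol F3. Coupling of F3 with 5 under the step 6 conditions gives (2S,4E)-2-{2-(benzyloxy)-4-[(6-methyl-2,2-diphenyl-1,3-benzodioxol-4-yl)methyl]phenyl}-6-methylhept-4-en-2-ol F4, and hydrogenation under the step 7 conditions gives 13. This route is also 7 steps in total, with a longest linear sequence of 5.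

Step 4. The titanium-assisted direct borylation is a known reaction type, but a primary propargylic alcohol with an alkyl-substituted alkyne may give protodeboration or incomplete conversion, and 9 has to be distilled free of B2pin2. The fallback sets out from 8 and comes back at 9. Alcohol 8 is acylated (ClCO2Me, pyridine, CH2Cl2, 0 °C) to methyl 4-methylpent-2-yn-1-yl carbonate F5, which undergoes the established copper-catalysed SN2′ borylation of propargylic carbonates (B2pin2, CuO-t-Bu 5 mol %, Xantphos, THF, rt). The leaving group is then activated covalently instead of by a Lewis acid, and the catalyst is turned over by the methoxide released on decarboxylation. This costs one extra step.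

Step 6. The ortho-oxygenated benzylic boronate may protodeboronate faster than it transmetalates. The fallback sets out from 2 and 11 and comes back at 13; it makes the diarylmethane by carbonyl addition and hydrogenolysis instead of cross-coupling. Ketal 2 is lithiated as in step 2 (aryllithium 3) and quenched with DMF to give 6-methyl-2,2-diphenyl-1,3-benzodioxole-4-carbaldehyde F6. Bromide 11 is treated with n-BuLi (2.2 equiv, THF, −78 °C; alkoxide formation, then bromine–lithium exchange) to give the dilithio species lithium (2S)-2-[2-(benzyloxy)-4-lithiophenyl]-6-methylhept-4-yn-2-olate F7, which adds to F6 to give, after work-up, the diaryl carbinol (2S)-2-{2-(benzyloxy)-4-[hydroxy(6-methyl-2,2-diphenyl-1,3-benzodioxol-4-yl)methyl]phenyl}-6-methylhept-4-yn-2-ol F8 as a mixture of carbinol epimers. Hydrogenation (H2, 10% Pd/C, EtOAc/MeOH, rt) reduces the alkyne, removes both protecting groups and hydrogenolyses the doubly benzylic secondary C–OH to CH2, giving 13. The tertiary mono-benzylic alcohol is expected to be cleaved much more slowly, so the reaction is stopped once F8-derived carbinol is consumed.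

**Further compounds**
F1 | step 5 | diisopropyl (2S)-2-[2-(benzyloxy)-4-bromophenyl]pent-4-en-2-yl borate | Brc1ccc([C@@](C)(OB(OC(C)C)OC(C)C)CC=C)c(OCc2ccccc2)c1
F2 | step 5 | (2S)-2-[2-(benzyloxy)-4-bromophenyl]pent-4-en-2-ol | Brc1ccc([C@@](C)(O)CC=C)c(OCc2ccccc2)c1
F3 | step 5 | (2S,4E)-2-[2-(benzyloxy)-4-bromophenyl]-6-methylhept-4-en-2-ol | Brc1ccc([C@@](C)(O)C/C=C/C(C)C)c(OCc2ccccc2)c1
F4 | step 5 | (2S,4E)-2-{2-(benzyloxy)-4-[(6-methyl-2,2-diphenyl-1,3-benzodioxol-4-yl)methyl]phenyl}-6-methylhept-4-en-2-ol | Cc1cc(Cc2ccc([C@@](C)(O)C/C=C/C(C)C)c(OCc3ccccc3)c2)c2OC(c3ccccc3)(c3ccccc3)Oc2c1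
F5 | step 4 | methyl 4-methylpent-2-yn-1-yl carbonate | COC(=O)OCC#CC(C)C
F6 | step 6 | 6-methyl-2,2-diphenyl-1,3-benzodioxole-4-carbaldehyde | Cc1cc(C=O)c2OC(c3ccccc3)(c3ccccc3)Oc2c1
F7 | step 6 | lithium (2S)-2-[2-(benzyloxy)-4-lithiophenyl]-6-methylhept-4-yn-2-olate | [Li]c1ccc([C@@](C)(O[Li])CC#CC(C)C)c(OCc2ccccc2)c1
F8 | step 6 | (2S)-2-{2-(benzyloxy)-4-[hydroxy(6-methyl-2,2-diphenyl-1,3-benzodioxol-4-yl)methyl]phenyl}-6-methylhept-4-yn-2-ol | Cc1cc(C(O)c2ccc([C@@](C)(O)CC#CC(C)C)c(OCc3ccccc3)c2)c2OC(c3ccccc3)(c3ccccc3)Oc2c1
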